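With a small charge of reagent, 0.87 equiv, the south-west run stops early: it reads substrate 39.8% at 4.00 h and 39.6% at 15.0 h, flat within the scatter. The north-west and west runs are flat too, so we reckon by equivalents, not hours.

| setting | south-west | north-west | west | Saturday's | Sunday's | Friday's |
|---|---|---|---|---|---|---|
| substrate | 0.10 M | 0.10 M | 0.10 M | 0.10 M | 0.10 M | 0.10 M |
| reagent | 0.87 equiv | 1.5 equiv | 1.8 equiv | 1.20 equiv | 1.60 equiv | 2.00 equiv |
| remark | run made earlier | run made earlier | run made earlier |  |  |  |
| time |  |  |  | 30 h | 30 h | 30 h |

| run | time / h | substrate / % | tris adduct / % |
|---|---|---|---|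
| south-west | 4.00 | 39.8 | 6.1 |
| south-west | 8.00 | 40.3 | 7.0 |
| south-west | 12.0 | 40.7 | 5.5 |
| south-west | 15.0 | 39.6 | 5.1 |
| north-west | 1.33 | 19.3 | 20.0 |
| north-west | 3.00 | 18.5 | 21.4 |
| north-west | 6.00 | 18.5 | 21.2 |
| north-west | 15.0 | 19.3 | 21.5 |
| west | 2.00 | 11.8 | 31.7 |
| west | 5.00 | 13.1 | 33.2 |
| west | 10.0 | 11.5 | 31.6 |
| west | 15.0 | 11.6 | 33.1 |

(standard deviation of a reading: 0.5 percentage points)

* part of the substrate that has reacted at the end, Saturday's
* part of the substrate that has reacted at the end, Sunday's
* part of the substrate that has reacted at the end, Friday's
* what raising the equivalents of reagent from its lowest to its highest value here does to the part of the substrate that has reacted (changes below 5 percentage points count as none) (it falls / it rises / no change)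

- amounts and yields of by-product count idle adduct too
- candidate steps: substrate + reagent -> mono adduct + by-product; reagent + mono adduct -> double product + by-product; reagent + double product -> tris adduct + by-product; reagent + by-product <-> idle adduct

Take Saturday's 1.20 equiv and two extremes. If adducts took no reagent, the first equivalent would consume the substrate and none of it would remain. If each mono adduct ran straight on to tris adduct, every substrate would cost 3 equivalents, leaving a fraction 60.0%. The real flask should lie between, as the south-west run does: its 39.6% of substrate stands between 13.0% and 71.0%, its own two extremes of the second kind and of no substrate cost beyond one equivalent each.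

So we freeze one number, the take-up number: ln(charge over substrate left, mean of the readings) per equivalent of reagent. It drifts slowly, so each flask borrows it from the nearest run with a smaller charge of reagent:

south-west, for Saturday's: 1.05, left 28.4%, reacted 71.6%

north-west, for Sunday's: 1.11, reacted 83.1%

west, for Friday's: 1.18, reacted 90.5%

We therefore expect a rise of 19 percentage points.

The forecast gives 72.5%, 84% and 91.5%, and says it rises; it calls the composition “set by the equivalents and the selectivity, not by time”. On Friday's it stands above ours.

The flasks give 72.5%, 83.6% and 91.3%: it rises, by 19 points.

    substrate + reagent → mono adduct + by-product (k = 67.8 M⁻¹ h⁻¹)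
    reagent + mono adduct → double product + by-product (k = 62.2 M⁻¹ h⁻¹)
    reagent + double product → tris adduct + by-product (k = 63.1 M⁻¹ h⁻¹)
    reagent + by-product ⇌ idle adduct, settled at all times (K = 7.84 M⁻¹)

The forecast holds. In Saturday's flask the first step's half-life, 0.085 h with the other concentrations as charged, is short against 30 h. The flask ends with 0% of its reagent, the limiting reagent, and 28% of its substrate; ten times as long changes nothing. Its own take-up number comes to 1.07, against our 1.05.

A flask like Saturday's with 0.480 equiv of reagent should, by 1.05, keep 60.4% of its substrate. It keeps 61.3%.

The numbers in the tables come from a simulation for an exercise, noise included.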